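(The readings are calculated with made-up constants, and the scatter is random.)

In a one-step world, Q + E giving G, the percent of G climbs at first in a straight line, with a slope in proportion to the charge at fixed equivalents.

| flask | Q | E | remark | time |
|---|---|---|---|---|
| maple | 15 mM | 1 equiv | run made earlier |  |
| birch | 7.5 mM | 1 equiv | run made earlier |  |
| alder | 30 mM | 1 equiv | run made earlier |  |
| violet | 15 mM (fed, over 5.0 h) | 1.00 equiv | all else is in the flask from the start; the feed brings no volume worth counting | 6.0 h |
| teal | 15 mM | 1.00 equiv | everything together at the start | 6.0 h |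
| blue | 15 mM | 1.00 equiv (fed, over 5.0 h) | all else is in the flask from the start; the feed brings no volume worth counting | 6.0 h |
| green | 15 mM | 1.00 equiv (in portions, 4, over 5.0 h) | first portion at the start, last at 5.0 h | 6.0 h |

| run | time / h | G / % | Q / % |
|---|---|---|---|
| maple | 0.250 | 1 | 100 |
| maple | 0.667 | 0 | 99 |
| maple | 1.33 | 3 | 95 |
| maple | 2.00 | 6 | 97 |
| maple | 3.00 | 10 | 91 |
| maple | 4.00 | 12 | 89 |
| birch | 1.00 | 0 | 100 |
| birch | 2.00 | 0 | 99 |
| birch | 3.00 | 5 | 97 |
| birch | 4.00 | 5 | 95 |
| birch | 5.00 | 6 | 95 |
| birch | 6.00 | 5 | 95 |
| alder | 1.00 | 11 | 93 |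
| alder | 2.00 | 34 | 64 |
| alder | 3.00 | 55 | 45 |
| alder | 4.00 | 66 | 35 |
| alder | 5.00 | 70 | 27 |
| alder | 6.00 | 71 | 26 |

(readings scatter by 1.5 percentage points)



- which flask leads in amount of G, in percent of the Q charged ("all alike" within 1.5 percentage points) (violet / teal / blue / green / all alike)
- how much G is there at the end, in percent of the Q charged: violet
- how much G is there at the end, in percent of the Q charged: teal
- how much G is there at the end, in percent of the Q charged: blue
- how much G is there at the end, in percent of the Q charged: green

Alder curves upward instead, and birch still reads 0 % at 2.00 h. Maple, which has teal's recipe, goes from 6 % at 2.00 h to 12 % at 4.00 h, and alder goes from 11 % at 1.00 h to 34 % at 2.00 h. So I take the making of G to feed itself (autocatalysis) and carry one quantity: maple's doubling time, as read from these two scattered readings, τ = 2.00 h, the hours in which G doubles. Alder reads 0.614 h. I expect τ to go inversely with Q times E, which predicts a factor of 4.00 between these runs; the readings, with their scatter, give 3.26.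

For teal, the ceiling is maple's doubling carried on undisturbed to 6.0 h: 24.0 %. For the floor, alder and birch both move within the scatter between 5.00 h and 6.00 h, so I hold maple's late pace until 5.00 h and then stop it, which gives 15.0 %.

In violet, blue and green about 0.5 of the fed partner's charge has gone in on average during the feed, so as a rough figure I take τ as 4.00 h. Maple's doubling line runs back to a notional 3.00 % at the start, though no G is charged; from that figure I reckon each of these flasks at about 8.49 %. That is less than teal's floor, so I expect teal to lead.

The forecast says teal leads, with teal 16 %, inside my bracket, and violet 4 %, blue 4 % and green 5 %, on the ground that “high early concentration is what pays”.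

The flasks give teal the lead: teal 21.6 %, violet 7.60 %, blue 10.4 %, green 10.0 %.

    Q + E + L → G + 2 L (k = 2400 L² mol⁻² h⁻¹)
    Q + E → G + L (k = 1.20 L mol⁻¹ h⁻¹)
    E → Z (k = 0.0990 h⁻¹)

Teal's G goes from 8.85 % at 3.00 h to 21.6 % at 6.0 h, an average doubling time of 2.33 h, longer than the carried τ. At 6.00 h in teal, the step through L, the by-product made with G, uses Q 6.5 times as fast as the plain step. A neighbour of teal with 25 mM of Q, at the same equivalents, has a reckoned τ of 0.720 h and ends at 61.4 %.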